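**Plan**

- Retrosynthesis (ring numbering: C1 carbonyl, C2=C3 alkene, C5 carbinol carbon): after O–Si cleavage the cyclohexenone is cut at C2=C3 and at C5–C6. This gives (3S)-3-silyloxydocosanal and a three-carbon linchpin (future C6–C1–C2) with a diazo group at one end and a Z-selective phosphonate at the other.
- Enabling feature: in the open chain, C5 carries a single hydrogen that is tertiary and alpha to oxygen. Once the cis C2=C3 bond exists, it lies 1,6 to the keto-carbenoid carbon C6, so C5–C6 can be made by C–H insertion with retention instead of by addition to a ketone.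
- Forward: icosanoyl chloride → β-keto ester → asymmetric hydrogenation → silyl ether → aldehyde. The chain is joined to the linchpin by olefination and the only ring is closed by carbenoid insertion in the same flask; desilylation ends the route.
- Stereochemistry: the single stereocenter is set as a secondary carbinol by (S)-BINAP/ruthenium hydrogenation and is carried, unchanged in space, into the tertiary carbinol.

Key step: step 6

Assumption: 2-[bis(2,2,2-trifluoroethoxy)phosphoryl]acetic acid 8, the free acid of the commercial Still–Gennari ester, is taken as a purchasable reagent.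

**Route**

Step 1
Reactants: 1 icosanoyl chloride; 2 Meldrum's acid (2,2-dimethyl-1,3-dioxane-4,6-dione)
Product: 4 methyl 3-oxodocosanoate, via acyl Meldrum's acid 3 (not isolated)
Conditions: pyridine, CH2Cl2, 0 °C to rt; then MeOH, reflux
Reagents that add atoms: methanol, CO
Why: C-acylation of Meldrum's acid followed by methanolysis with loss of acetone and CO2 is the standard Meldrum's acid route to β-keto esters and should tolerate the long saturated chain.

Step 2
Reactants: 4 methyl 3-oxodocosanoate
Product: 5 methyl (3S)-3-hydroxydocosanoate
Conditions: H2 (50 atm), RuCl2[(S)-BINAP] (0.5 mol %), MeOH–CH2Cl2, 50 °C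
Reagents that add atoms: none
Why: Noyori asymmetric hydrogenation of a β-keto ester; the substrate chelates ruthenium through both carbonyl oxygens and the (S)-BINAP ligand should deliver hydrogen to the face that gives the (S)-carbinol, as it does for simple 3-oxoalkanoates.

Step 3
Reactants: 5 methyl (3S)-3-hydroxydocosanoate
Product: 6 methyl (3S)-3-[(triethylsilyl)oxy]docosanoate
Conditions: Et3SiCl, imidazole, DMF–CH2Cl2, 0 °C to rt
Reagents that add atoms: chlorotriethylsilane, CC[Si](Cl)(CC)CC
Why: Routine silylation of a secondary alcohol; the silyl ether masks the O–H, which a carbenoid would attack, while keeping the carbinol C–H electron-rich, and the stereocenter is not touched.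

Step 4
Reactants: 6 methyl (3S)-3-[(triethylsilyl)oxy]docosanoate
Product: 7 (3S)-3-[(triethylsilyl)oxy]docosanal
Conditions: i-Bu2AlH (1.1 equiv), CH2Cl2–toluene, −78 °C; MeOH, then aqueous Rochelle salt
Reagents that add atoms: none
Why: Low-temperature partial reduction of a methyl ester stops at the aluminium hemiacetal, which releases the aldehyde only on work-up; the β-silyloxy stereocenter is not epimerisable.

Step 5
Reactants: 8 2-[bis(2,2,2-trifluoroethoxy)phosphoryl]acetic acid
Product: 10 bis(2,2,2-trifluoroethyl) (3-diazo-2-oxopropyl)phosphonate, via acid chloride 9 (not isolated)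
Conditions: (COCl)2, DMF (cat.), CH2Cl2, 0 °C to rt, evaporate; then Me3SiCHN2, MeCN–THF, 0 °C
Reagents that add atoms: (trimethylsilyl)diazomethane, C[Si](C)(C)C=[N+]=[N-]
Why: Acylation of a diazoalkane by an acid chloride (Arndt–Eistert-type diazoketone synthesis); chloride removes the silyl group from the acylated intermediate, so no acid is left to destroy the diazoketone.

Step 6
Reactants: 7 (3S)-3-[(triethylsilyl)oxy]docosanal; 10 bis(2,2,2-trifluoroethyl) (3-diazo-2-oxopropyl)phosphonate
Product: 12 (5S)-5-nonadecyl-5-[(triethylsilyl)oxy]cyclohex-2-en-1-one, via cis-diazoketone 11 (not isolated)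
Conditions: K2CO3, 18-crown-6 (cat.), toluene, −20 to 0 °C; then CH2Cl2, Rh2(O2CC7H15)4 (2 mol %), 0 to 40 °C, same flask
Reagents that add atoms: none
Why: Proposed new method: the potassium anion of 10 adds to aldehyde 7 and the electron-poor bis(trifluoroethyl) phosphonate collapses under kinetic control to the cis-enone (Still–Gennari variant of the Horner–Wadsworth–Emmons reaction), which makes the C2=C3 bond and holds the diazo carbon C6 next to C5; the dirhodium tetracarboxylate (divalent rhodium) then expels N2 and the electrophilic keto-carbenoid inserts into the C5–H bond through a three-centre transition state, which makes the C5–C6 bond. The closest known reaction types are Z-selective olefination with diazo-bearing phosphonates followed by carbenoid N–H insertion to six-membered aza-enones, and rhodium-carbenoid insertion into tertiary C–H bonds alpha to an ether oxygen. The only ring formed, the cyclohexenone, is closed by 1,6-insertion (carbenoid carbon to the sixth atom of the chain), which the cis double bond and the three sp2 atoms of the tether make geometrically easy. No new stereocenter is created: the hydrogen on (S)-configured C5 is replaced from the front side by C6, so the secondary silyl ether stereocenter of 7 should become the fully substituted carbinol carbon with retention. The step needs Z-selectivity in the olefination, which the trifluoroethyl phosphonate and the crown-separated potassium ion should secure. It also needs site selectivity in the insertion, which should follow because C5–H is tertiary and activated by the silyloxy oxygen, whereas the competing 1,5 C4–H bonds are beta to oxygen and allylic to an electron-poor enone, and the O–H is masked.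

Step 7
Reactants: 12 (5S)-5-nonadecyl-5-[(triethylsilyl)oxy]cyclohex-2-en-1-one
Product: 13 (5S)-5-hydroxy-5-nonadecylcyclohex-2-en-1-one
Conditions: HF·pyridine, pyridine, THF, 0 °C
Reagents that add atoms: none
Why: Buffered fluoride cleavage of a tertiary triethylsilyl ether at low temperature should avoid both acid- and base-induced loss of water from the β-hydroxy enone; the stereocenter is not involved.

**Compound list**

1 | icosanoyl chloride | CCCCCCCCCCCCCCCCCCCC(=O)Cl | starting material
2 | Meldrum's acid (2,2-dimethyl-1,3-dioxane-4,6-dione) | CC1(C)OC(=O)CC(=O)O1 | starting material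
3 | 5-(1-hydroxyicosylidene)-2,2-dimethyl-1,3-dioxane-4,6-dione (acyl Meldrum's acid, not isolated) | CCCCCCCCCCCCCCCCCCCC(O)=C1C(=O)OC(C)(C)OC1=O | intermediate
4 | methyl 3-oxodocosanoate | CCCCCCCCCCCCCCCCCCCC(=O)CC(=O)OC | intermediate
5 | methyl (3S)-3-hydroxydocosanoate | CCCCCCCCCCCCCCCCCCC[C@H](O)CC(=O)OC | intermediate
6 | methyl (3S)-3-[(triethylsilyl)oxy]docosanoate | CCCCCCCCCCCCCCCCCCC[C@H](O[Si](CC)(CC)CC)CC(=O)OC | intermediate
7 | (3S)-3-[(triethylsilyl)oxy]docosanal | CCCCCCCCCCCCCCCCCCC[C@H](O[Si](CC)(CC)CC)CC=O | intermediate
8 | 2-[bis(2,2,2-trifluoroethoxy)phosphoryl]acetic acid | OC(=O)CP(=O)(OCC(F)(F)F)OCC(F)(F)F | starting material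
9 | 2-[bis(2,2,2-trifluoroethoxy)phosphoryl]acetyl chloride (not isolated) | ClC(=O)CP(=O)(OCC(F)(F)F)OCC(F)(F)F | intermediate
10 | bis(2,2,2-trifluoroethyl) (3-diazo-2-oxopropyl)phosphonate | [N-]=[N+]=CC(=O)CP(=O)(OCC(F)(F)F)OCC(F)(F)F | intermediate
11 | (3Z,6S)-1-diazo-6-[(triethylsilyl)oxy]pentacos-3-en-2-one (not isolated) | CCCCCCCCCCCCCCCCCCC[C@H](O[Si](CC)(CC)CC)C/C=C\C(=O)C=[N+]=[N-] | intermediate
12 | (5S)-5-nonadecyl-5-[(triethylsilyl)oxy]cyclohex-2-en-1-one | CCCCCCCCCCCCCCCCCCC[C@]1(O[Si](CC)(CC)CC)CC=CC(=O)C1 | intermediate
13 | (5S)-5-hydroxy-5-nonadecylcyclohex-2-en-1-one | CCCCCCCCCCCCCCCCCCC[C@]1(O)CC=CC(=O)C1 | target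

**Step count**

Total steps: 7. Longest linear sequence: 6 (steps 1, 2, 3, 4, 6, 7); step 5 is a one-step side branch.

**Steps most likely to fail**

Step 6. What may go wrong:
- the olefination may give too much of the trans-enone, which cannot cyclise;
- carbonate, crown ether or phosphate salts may inhibit the rhodium catalyst (first remedy: pass the toluene solution through a short silica pad before adding the catalyst);
- the carbenoid may react elsewhere, by insertion into the allylic C4–H bonds to close a five-membered ring, by attack on the silyl ether oxygen, or by dimerisation.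

The fallback uses known chemistry only. It sets out from 4 and comes back at 13. Michael addition of 4 to but-3-en-2-one (NaOMe cat., MeOH) should give methyl 2-icosanoyl-5-oxohexanoate F1. Aldol condensation of the methyl ketone onto the chain ketone (Robinson annulation; NaOMe, MeOH, reflux) should close it to the Hagemann-type ester methyl 2-nonadecyl-4-oxocyclohex-2-ene-1-carboxylate F2. Saponification gives 2-nonadecyl-4-oxocyclohex-2-ene-1-carboxylic acid F3, which should lose CO2 on warm acidification to give 3-nonadecylcyclohex-2-en-1-one F4. Amine-salt-catalysed asymmetric nucleophilic epoxidation of this cyclic enone is done with aqueous H2O2 and a 9-amino-9-deoxy-epi-cinchona primary amine salt. The quinine- or quinidine-derived antipode is chosen according to which delivers the required epoxide, (1S,6S)-6-nonadecyl-7-oxabicyclo[4.1.0]heptan-2-one F5. Reductive cleavage of the epoxide C–O bond alpha to the ketone (PhSeSePh, NaBH4, AcOH, EtOH) should leave the tertiary C–O bond intact and give (3S)-3-hydroxy-3-nonadecylcyclohexan-1-one F6. Kinetic enolisation toward C6 (LDA, 2.2 equiv, THF, −78 °C) and dehydrogenation with N-tert-butylbenzenesulfinimidoyl chloride should then give 13. The other alpha carbon cannot give an enone because its neighbour is fully substituted.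

Step 7. What may go wrong: loss of water from the β-hydroxy enone during or after desilylation (E1cB under basic fluoride, ionisation under acid), followed by tautomerisation to the phenol.

The fallback sets out from 12 and comes back at 13; the ketone is taken out of play while the silyl group is removed. Luche reduction (NaBH4, CeCl3·7H2O, MeOH, −40 °C) should give (5S)-5-nonadecyl-5-[(triethylsilyl)oxy]cyclohex-2-en-1-ol F7 as a mixture of C1 epimers, which does not matter. With no carbonyl left, Bu4NF in THF can remove the silyl group without β-elimination to give (1S)-1-nonadecylcyclohex-4-ene-1,3-diol F8. MnO2 in CH2Cl2 should then oxidise only the allylic secondary alcohol and return 13 under neutral conditions.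

Step 4. What may go wrong: over-reduction to the primary alcohol or incomplete conversion, because the waxy C22 ester dissolves poorly at −78 °C and the aluminium hemiacetal may break down before the quench.

The fallback sets out from 6 and comes back at 7 by a two-step redox detour. Exhaustive reduction (LiBH4, THF–MeOH, 0 °C to rt) gives (3S)-3-[(triethylsilyl)oxy]docosan-1-ol F9. Oxidation with Dess–Martin periodinane (NaHCO3, CH2Cl2, 0 °C to rt) then gives 7 under conditions in which the substrate is soluble and the β-silyloxy aldehyde does not meet strong base.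

Further compounds
F1 | step 6 | methyl 2-icosanoyl-5-oxohexanoate | CCCCCCCCCCCCCCCCCCCC(=O)C(CCC(C)=O)C(=O)OC
F2 | step 6 | methyl 2-nonadecyl-4-oxocyclohex-2-ene-1-carboxylate | COC(=O)C1CCC(=O)C=C1CCCCCCCCCCCCCCCCCCC
F3 | step 6 | 2-nonadecyl-4-oxocyclohex-2-ene-1-carboxylic acid | OC(=O)C1CCC(=O)C=C1CCCCCCCCCCCCCCCCCCC
F4 | step 6 | 3-nonadecylcyclohex-2-en-1-one | O=C1CCCC(=C1)CCCCCCCCCCCCCCCCCCC
F5 | step 6 | (1S,6S)-6-nonadecyl-7-oxabicyclo[4.1.0]heptan-2-one | CCCCCCCCCCCCCCCCCCC[C@@]12O[C@@H]1C(=O)CCC2
F6 | step 6 | (3S)-3-hydroxy-3-nonadecylcyclohexan-1-one | CCCCCCCCCCCCCCCCCCC[C@]1(O)CCCC(=O)C1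
F7 | step 7 | (5S)-5-nonadecyl-5-[(triethylsilyl)oxy]cyclohex-2-en-1-ol | CCCCCCCCCCCCCCCCCCC[C@]1(O[Si](CC)(CC)CC)CC=CC(O)C1
F8 | step 7 | (1S)-1-nonadecylcyclohex-4-ene-1,3-diol | CCCCCCCCCCCCCCCCCCC[C@]1(O)CC=CC(O)C1
F9 | step 4 | (3S)-3-[(triethylsilyl)oxy]docosan-1-ol | CCCCCCCCCCCCCCCCCCC[C@H](O[Si](CC)(CC)CC)CCO
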